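**Plan**
- Retrosynthesis: the aryl B–C7' bond is cut first (key step), then the aryl A–C7 bond. This leaves two aryl bromides (23 with arm 1, 39 with arm 2) and the lactone–acetal 10. Each arylglycerol unit is cut at Cα–Cβ (aldol) and at O–CH2 (ether); units 1 and 2 both come from one threo phenol diol, 18.
- Enabling feature: C7 and C7' of the cis-fused 3,7-dioxabicyclo[3.3.0]octane are acetal-type carbons, each bonded to a ring oxygen (O1 in ring A, O2 in ring B). Each aryl–C bond can therefore be made by capture of a bicyclic oxocarbenium ion on its convex face.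
- Forward: Michael adduct 6 → ring A (methyl acetal) → ring B (lactone) → aryl A at C7 → lactol → sulfone → aryl B with its two-unit arm at C7' → deprotection.
- Stereochemistry: C8/C8' from an enamine-catalysed Michael addition; C7 and C7' from exo attack on the oxocarbenium ions; threo units from Evans syn-aldol reactions; erythro units by Mitsunobu inversion at Cα.

Key step: step 25

Remark: lignan locants are used (C7, C8, C9 on the aryl A side of the furofuran; C7', C8', C9' on the aryl B side; Cα, Cβ, Cγ in each arylglycerol unit; unit 1 on aryl A, unit 2 and unit 3 on aryl B). Both enantiomers of 4-benzyl-3-(chloroacetyl)-1,3-oxazolidin-2-one are taken as commercial, and anomeric mixtures are carried forward.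

**Core (lactone–sulfone 11)**

Step 1
Reactants: 1 (tert-butyldimethylsilyloxy)acetaldehyde; 2 nitromethane
Product: 4 tert-butyldimethyl{[(2E)-3-nitroprop-2-en-1-yl]oxy}silane, via nitro alcohol 3 (not isolated)
Conditions: MeNO2 (5 equiv), Et3N (cat.), THF, 0 °C; then MsCl, Et3N, CH2Cl2, −10 → 0 °C
Reagents that add atoms: none
Why: Henry addition followed by mesylation and E1cB loss of methanesulfonate gives the more stable E-nitroalkene; no stereocenter is formed.

Step 2
Reactants: 4 nitroalkene; 5 3-[(tert-butyldimethylsilyl)oxy]propanal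
Product: 6 (2R,3S)-2,3-bis{[(tert-butyldimethylsilyl)oxy]methyl}-4-nitrobutanal
Conditions: (R)-2-[diphenyl(trimethylsilyloxy)methyl]pyrrolidine (10 mol %), 4-nitrophenol (10 mol %), toluene, 0 °C
Reagents that add atoms: none
Why: Enamine-catalysed Michael addition of an aldehyde to a nitroalkene, in which the (E)-enamine of 5 reacts on the face remote from the diphenyl(silyloxy)methyl group through an acyclic synclinal transition state, so that C8 (2R) and C8' (3S) are set together as the syn adduct.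

Step 3
Reactants: 6 nitro aldehyde
Product: 8 [(3R,4S)-2-methoxy-4-(nitromethyl)oxolan-3-yl]methanol, via dimethyl acetal 7 (not isolated)
Conditions: camphorsulfonic acid (20 mol %), MeOH, 0 °C → rt; Et3N quench
Reagents that add atoms: methanol, CO
Why: Acid-catalysed acetalization and methanolysis of both primary silyl ethers, after which the C9' hydroxyl closes the five-membered methyl acetal (ring A, O1–C7) faster than the α-center can enolize; C8 and C8' are not touched.

Step 4
Reactants: 8 nitro alcohol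
Product: 10 (1R,5R)-6-methoxy-3,7-dioxabicyclo[3.3.0]octan-2-one, via hydroxy acid 9 (not isolated)
Conditions: NaNO2 (3 equiv), AcOH (10 equiv), DMSO, 35 °C; acidic work-up
Reagents that add atoms: sodium nitrite, [Na+].[O-]N=O
Why: Nef-type oxidation of the primary nitro group by nitrous acid (through the nitrolic acid) gives the carboxylic acid, which lactonizes onto the cis C9 hydroxyl to close ring B with the stereocenters unchanged.

Step 5
Reactants: 10 lactone–acetal
Product: 11 (1R,5R)-6-(phenylsulfonyl)-3,7-dioxabicyclo[3.3.0]octan-2-one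
Conditions: PhSO2H (1.5 equiv), CaCl2, CH2Cl2, rt
Reagents that add atoms: benzenesulfinic acid, O=S(O)c1ccccc1
Why: Acid-catalysed exchange of the acetal methoxy group for benzenesulfinate through the oxocarbenium ion gives the anomeric sulfone, whose anomeric configuration is lost again on ionization.

**Common threo unit (phenol diol 18)**

Step 6
Reactants: 12 4-bromo-2,6-dimethoxyphenol; 13 (4R)-4-benzyl-3-(chloroacetyl)-1,3-oxazolidin-2-one
Product: 14 (4R)-4-benzyl-3-[(4-bromo-2,6-dimethoxyphenoxy)acetyl]-1,3-oxazolidin-2-one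
Conditions: K2CO3, DMF, rt
Reagents that add atoms: none
Why: Williamson etherification, in which the phenoxide displaces chloride from the α-chloro imide by SN2 faster than it attacks the imide carbonyl groups.

Step 7
Reactants: 14 imide; 15 4-formyl-2-methoxyphenyl acetate
Product: 17 (4R)-4-benzyl-3-[(2R,3S)-3-(4-acetoxy-3-methoxyphenyl)-2-(4-bromo-2,6-dimethoxyphenoxy)-3-hydroxypropanoyl]-1,3-oxazolidin-2-one, via boron enolate 16 (not isolated)
Conditions: Bu2BOTf, i-Pr2NEt, CH2Cl2, −78 → 0 °C; 15, −78 → 0 °C; pH 7 buffer, MeOH, H2O2, 0 °C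
Reagents that add atoms: none
Why: Evans syn-aldol reaction, in which the (Z)-boron enolate reacts through a closed chair transition state on the face away from the benzyl group of the (R)-auxiliary and so sets Cβ and Cα of the threo unit (αS,βS after reduction) that serves both unit 1 and unit 2, the aryl acetate not being enolized.

Step 8
Reactants: 17 aldol adduct
Product: 18 (1S,2S)-2-(4-bromo-2,6-dimethoxyphenoxy)-1-(4-hydroxy-3-methoxyphenyl)propane-1,3-diol
Conditions: LiBH4 (excess), THF, 0 °C → rt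
Reagents that add atoms: none
Why: LiBH4 cleaves the N-acyloxazolidinone reductively to the primary alcohol, returns the auxiliary and also reduces off the aryl acetate, which exposes the phenol without touching the stereocenters or the aryl bromide.

**Aryl bromide A (23, erythro unit 1)**

Step 9
Reactants: 18 phenol diol
Product: 19 (1S,2S)-1-[4-(benzyloxy)-3-methoxyphenyl]-2-(4-bromo-2,6-dimethoxyphenoxy)propane-1,3-diol
Conditions: BnBr (1.1 equiv), K2CO3, DMF, rt
Reagents that add atoms: benzyl bromide, BrCc1ccccc1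
Why: Chemoselective Williamson etherification, since K2CO3 deprotonates only the phenol and the phenoxide displaces bromide from benzyl bromide while the two aliphatic hydroxyls and the stereocenters are untouched.

Step 10
Reactants: 19 diol
Product: 20 (1S,2S)-1-[4-(benzyloxy)-3-methoxyphenyl]-2-(4-bromo-2,6-dimethoxyphenoxy)-3-[(tert-butyldimethylsilyl)oxy]propan-1-ol
Conditions: TBSCl (1.1 equiv), imidazole, CH2Cl2, 0 °C
Reagents that add atoms: tert-butyldimethylsilyl chloride, CC(C)(C)[Si](C)(C)Cl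
Why: Selective silylation of the primary hydroxyl, which is far less hindered than the benzylic secondary one.

Step 11
Reactants: 20 alcohol
Product: 21 (1R,2S)-1-[4-(benzyloxy)-3-methoxyphenyl]-2-(4-bromo-2,6-dimethoxyphenoxy)-3-[(tert-butyldimethylsilyl)oxy]propyl 4-nitrobenzoate
Conditions: PPh3, diisopropyl azodicarboxylate, 4-nitrobenzoic acid, toluene, 0 °C → rt
Reagents that add atoms: 4-nitrobenzoic acid, O=C(O)c1ccc(cc1)[N+](=O)[O-]
Why: Mitsunobu reaction, in which the benzylic alkoxyphosphonium ion is displaced by 4-nitrobenzoate by SN2 with inversion at Cα, turning the threo into the erythro (αR,βS) unit.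

Step 12
Reactants: 21 nitrobenzoate
Product: 22 (1R,2S)-1-[4-(benzyloxy)-3-methoxyphenyl]-2-(4-bromo-2,6-dimethoxyphenoxy)-3-[(tert-butyldimethylsilyl)oxy]propan-1-ol
Conditions: K2CO3 (cat.), MeOH–THF, 0 °C → rt
Reagents that add atoms: none
Why: Base-catalysed transesterification removes the electron-poor benzoate by acyl–oxygen cleavage, so the Cα configuration is retained and the primary silyl ether survives.

Step 13
Reactants: 22 alcohol
Product: 23 aryl bromide A (αR,βS bis-silyl ether)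
Conditions: TBSOTf, 2,6-lutidine, CH2Cl2, −78 → 0 °C
Reagents that add atoms: tert-butyldimethylsilyl triflate, CC(C)(C)[Si](C)(C)OS(=O)(=O)C(F)(F)F
Why: Silylation of the hindered secondary alcohol with the reactive silyl triflate under weakly basic conditions.

**First arylation and activation of C7'**

Step 14
Reactants: 23 aryl bromide A; 11 lactone–sulfone
Product: 26 (1R,5R,6S)-6-(aryl A)-3,7-dioxabicyclo[3.3.0]octan-2-one, via aryllithium 24 (not isolated), via arylzinc bromide 25 (not isolated)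
Conditions: n-BuLi, THF, −78 °C; ZnBr2 (2 equiv), −78 → 0 °C; 11 (1.5 equiv), 0 °C → rt
Reagents that add atoms: none
Why: Bromine–lithium exchange and transmetalation give an arylzinc bromide that substitutes the anomeric sulfone through the ZnBr2-generated bicyclic oxocarbenium ion (known substitution of 2-sulfonyl cyclic ethers by organozinc reagents) on the convex face, anti to C9, which sets C7 as S with the aryl group exo, while the lactone is inert to the organozinc.

Step 15
Reactants: 26 aryl lactone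
Product: 27 (1R,5R,6S)-6-(aryl A)-3,7-dioxabicyclo[3.3.0]octan-2-ol
Conditions: i-Bu2AlH (1.2 equiv), CH2Cl2, −78 °C; aq. potassium sodium tartrate
Reagents that add atoms: none
Why: Partial reduction of the γ-lactone stops at the aluminium hemiacetal at −78 °C and gives the lactol without touching silyl, benzyl or aryl ethers.

Step 16
Reactants: 27 lactol
Product: 28 (1R,5R,6S)-6-(aryl A)-2-(phenylsulfonyl)-3,7-dioxabicyclo[3.3.0]octane
Conditions: PhSO2H (2 equiv), CaCl2, CH2Cl2, 0 °C → rt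
Reagents that add atoms: benzenesulfinic acid, O=S(O)c1ccccc1
Why: Exchange of the lactol hydroxyl for benzenesulfinate through the oxocarbenium ion, as in step 5, with CaCl2 as desiccant and an acid too weak to cleave the silyl ethers.

**Aryl bromide B (39, threo unit 2 and erythro unit 3)**

Step 17
Reactants: 18 phenol diol; 29 (4S)-4-benzyl-3-(chloroacetyl)-1,3-oxazolidin-2-one
Product: 30 (4S)-4-benzyl-3-({4-[(1S,2S)-2-(4-bromo-2,6-dimethoxyphenoxy)-1,3-dihydroxypropyl]-2-methoxyphenoxy}acetyl)-1,3-oxazolidin-2-one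
Conditions: K2CO3, DMF, rt
Reagents that add atoms: none
Why: Chemoselective Williamson etherification, since K2CO3 deprotonates only the phenol and the phenoxide displaces chloride from the (S)-imide.

Step 18
Reactants: 30 diol imide
Product: 31 bis-silyl ether of 30
Conditions: TBSOTf (2.5 equiv), 2,6-lutidine, CH2Cl2, −78 → 0 °C
Reagents that add atoms: tert-butyldimethylsilyl triflate, CC(C)(C)[Si](C)(C)OS(=O)(=O)C(F)(F)F
Why: Silylation of both hydroxyls with the silyl triflate, 2,6-lutidine being too weak a base to enolize the imide.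

Step 19
Reactants: 31 imide; 32 4-(benzyloxy)-3-methoxybenzaldehyde
Product: 34 syn-aldol adduct of 31 and 32 (new acyl unit 2S,3R), via boron enolate 33 (not isolated)
Conditions: Bu2BOTf, i-Pr2NEt, CH2Cl2, −78 → 0 °C; 32, −78 → 0 °C; pH 7 buffer, MeOH, H2O2, 0 °C
Reagents that add atoms: none
Why: Evans syn-aldol reaction in which the (S)-auxiliary overrides the remote stereocenters and sets Cβ and Cα of unit 3 as the threo (αR,βR after reduction) pair.

Step 20
Reactants: 34 aldol adduct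
Product: 35 diol (unit 3 αR,βR with free Cα and Cγ hydroxyls)
Conditions: LiBH4, THF, 0 °C
Reagents that add atoms: none
Why: Reductive cleavage of the N-acyloxazolidinone as in step 8, with the silyl ethers, the benzyl ether, the aryl bromide and all stereocenters unaffected.

Step 21
Reactants: 35 diol
Product: 36 Cγ-silyl ether of 35
Conditions: TBSCl (1.1 equiv), imidazole, CH2Cl2, 0 °C
Reagents that add atoms: tert-butyldimethylsilyl chloride, CC(C)(C)[Si](C)(C)Cl
Why: Selective silylation of the primary hydroxyl over the hindered benzylic one.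

Step 22
Reactants: 36 alcohol
Product: 37 Cα 4-nitrobenzoate of unit 3 (αS,βR)
Conditions: PPh3, diisopropyl azodicarboxylate, 4-nitrobenzoic acid, toluene, 0 °C → rt
Reagents that add atoms: 4-nitrobenzoic acid, O=C(O)c1ccc(cc1)[N+](=O)[O-]
Why: Mitsunobu reaction with SN2 inversion at the benzylic Cα of unit 3, which converts the threo into the erythro (αS,βR) unit.

Step 23
Reactants: 37 nitrobenzoate
Product: 38 erythro alcohol (unit 3 αS,βR)
Conditions: K2CO3 (cat.), MeOH–THF, 0 °C → rt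
Reagents that add atoms: none
Why: Base-catalysed transesterification by acyl–oxygen cleavage frees the Cα hydroxyl with retention, and the alkyl silyl ethers are stable.

Step 24
Reactants: 38 alcohol
Product: 39 aryl bromide B (unit 2 αS,βS; unit 3 αS,βR; four silyl ethers)
Conditions: TBSOTf, 2,6-lutidine, CH2Cl2, −78 → 0 °C
Reagents that add atoms: tert-butyldimethylsilyl triflate, CC(C)(C)[Si](C)(C)OS(=O)(=O)C(F)(F)F
Why: Silylation of the remaining secondary alcohol with the silyl triflate so that no acidic hydrogen is left for the metalation.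

**Fragment union and deprotection**

Step 25
Reactants: 39 aryl bromide B; 28 anomeric sulfone
Product: 42 (1R,2S,5R,6S)-2-(aryl B)-6-(aryl A)-3,7-dioxabicyclo[3.3.0]octane (hexa-silyl di-benzyl ether of the target), via aryllithium 40 (not isolated), via arylzinc bromide 41 (not isolated)
Conditions: 39 (1.3 equiv), n-BuLi, THF, −78 °C; ZnBr2 (2.5 equiv), −78 → 0 °C; 28, THF, 0 °C → rt
Reagents that add atoms: none
Why: ZnBr2 ionizes the anomeric sulfone of 28 to the bicyclic oxocarbenium ion at C7' (ring B), and arylzinc bromide 41 transfers its aryl group through the carbon that carried zinc; the closest known reaction type is the substitution of 2-(phenylsulfonyl) cyclic ethers by organozinc reagents, as used for C-aryl glycosides. No ring is closed. The new stereocenter C7' (S) is controlled by the cis-fused 3,7-dioxabicyclo[3.3.0]octane: C9' and ring A block the concave face, so the aryl group enters on the convex face and ends exo, trans to C9' and cis to H8'. The step needs ipso regioselectivity, which the C–Zn bond fixes para to the arm oxygen (electrophilic substitution of the 1,2,3-trioxygenated ring would go ortho to a methoxy group). It also needs chemoselectivity, which is secured because the arylzinc tolerates silyl, benzyl and aryl ethers and ZnBr2 in THF is too weak to ionize the benzylic C7–O1 bond.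

Step 26
Reactants: 42 protected target
Product: 43 di-O-benzyl target (both terminal phenols as benzyl ethers)
Conditions: Bu4NF (10 equiv), AcOH (10 equiv), THF, 0 °C → rt
Reagents that add atoms: none
Why: Fluoride-mediated cleavage of all six silyl ethers, buffered with AcOH so that the benzylic and furofuran C–O bonds are not exposed to strong base.

Step 27
Reactants: 43 di-O-benzyl ether
Product: 44 CNP0316493.3
Conditions: H2 (1 atm), Pd/C, EtOAc–MeOH, rt, stopped at full debenzylation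
Reagents that add atoms: none
Why: Hydrogenolysis of the two aryl benzyl ethers over Pd/C should be much faster under neutral conditions than cleavage of the benzylic C–O bonds of the furofuran and of the carbinols.

**Compound list**

1 | (tert-butyldimethylsilyloxy)acetaldehyde | O=CCO[Si](C)(C)C(C)(C)C | starting material
2 | nitromethane | C[N+](=O)[O-] | starting material
3 | 1-[(tert-butyldimethylsilyl)oxy]-3-nitropropan-2-ol (racemic) | O=[N+]([O-])CC(O)CO[Si](C)(C)C(C)(C)C | intermediate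
4 | tert-butyldimethyl{[(2E)-3-nitroprop-2-en-1-yl]oxy}silane | O=[N+]([O-])/C=C/CO[Si](C)(C)C(C)(C)C | intermediate
5 | 3-[(tert-butyldimethylsilyl)oxy]propanal | O=CCCO[Si](C)(C)C(C)(C)C | starting material
6 | (2R,3S)-2,3-bis{[(tert-butyldimethylsilyl)oxy]methyl}-4-nitrobutanal | O=C[C@@H](CO[Si](C)(C)C(C)(C)C)[C@H](CO[Si](C)(C)C(C)(C)C)C[N+](=O)[O-] | intermediate
7 | dimethyl acetal of 6 | COC(OC)[C@@H](CO[Si](C)(C)C(C)(C)C)[C@H](CO[Si](C)(C)C(C)(C)C)C[N+](=O)[O-] | intermediate
8 | [(3R,4S)-2-methoxy-4-(nitromethyl)oxolan-3-yl]methanol (both anomers) | COC1OC[C@H](C[N+](=O)[O-])[C@@H]1CO | intermediate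
9 | (3R,4R)-4-(hydroxymethyl)-5-methoxyoxolane-3-carboxylic acid (both anomers) | COC1OC[C@H](C(=O)O)[C@@H]1CO | intermediate
10 | (1R,5R)-6-methoxy-3,7-dioxabicyclo[3.3.0]octan-2-one (both anomers) | COC1OC[C@H]2[C@@H]1COC2=O | intermediate
11 | (1R,5R)-6-(phenylsulfonyl)-3,7-dioxabicyclo[3.3.0]octan-2-one (both anomers) | O=S(=O)(c1ccccc1)C1OC[C@H]2[C@@H]1COC2=O | intermediate
12 | 4-bromo-2,6-dimethoxyphenol | COc1cc(Br)cc(OC)c1O | starting material
13 | (4R)-4-benzyl-3-(chloroacetyl)-1,3-oxazolidin-2-one | O=C(CCl)N1[C@H](Cc2ccccc2)COC1=O | starting material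
14 | (4R)-4-benzyl-3-[(4-bromo-2,6-dimethoxyphenoxy)acetyl]-1,3-oxazolidin-2-one | COc1cc(Br)cc(OC)c1OCC(=O)N1[C@H](Cc2ccccc2)COC1=O | intermediate
15 | 4-formyl-2-methoxyphenyl acetate | COc1cc(C=O)ccc1OC(C)=O | starting material
16 | (Z)-dibutylboron enolate of 14 | CCCCB(CCCC)O/C(=C\Oc1c(OC)cc(Br)cc1OC)N1[C@H](Cc2ccccc2)COC1=O | intermediate
17 | (4R)-4-benzyl-3-[(2R,3S)-3-(4-acetoxy-3-methoxyphenyl)-2-(4-bromo-2,6-dimethoxyphenoxy)-3-hydroxypropanoyl]-1,3-oxazolidin-2-one | COc1cc(Br)cc(OC)c1O[C@@H](C(=O)N1[C@H](Cc2ccccc2)COC1=O)[C@@H](O)c1ccc(OC(C)=O)c(OC)c1 | intermediate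
18 | (1S,2S)-2-(4-bromo-2,6-dimethoxyphenoxy)-1-(4-hydroxy-3-methoxyphenyl)propane-1,3-diol (threo) | COc1cc(Br)cc(OC)c1O[C@@H](CO)[C@@H](O)c1ccc(O)c(OC)c1 | intermediate
19 | (1S,2S)-1-[4-(benzyloxy)-3-methoxyphenyl]-2-(4-bromo-2,6-dimethoxyphenoxy)propane-1,3-diol (threo) | COc1cc([C@H](O)[C@H](CO)Oc2c(OC)cc(Br)cc2OC)ccc1OCc1ccccc1 | intermediate
20 | (1S,2S)-1-[4-(benzyloxy)-3-methoxyphenyl]-2-(4-bromo-2,6-dimethoxyphenoxy)-3-[(tert-butyldimethylsilyl)oxy]propan-1-ol | COc1cc([C@H](O)[C@H](CO[Si](C)(C)C(C)(C)C)Oc2c(OC)cc(Br)cc2OC)ccc1OCc1ccccc1 | intermediate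
21 | (1R,2S)-1-[4-(benzyloxy)-3-methoxyphenyl]-2-(4-bromo-2,6-dimethoxyphenoxy)-3-[(tert-butyldimethylsilyl)oxy]propyl 4-nitrobenzoate | COc1cc([C@@H](OC(=O)c2ccc(cc2)[N+](=O)[O-])[C@H](CO[Si](C)(C)C(C)(C)C)Oc2c(OC)cc(Br)cc2OC)ccc1OCc1ccccc1 | intermediate
22 | (1R,2S)-1-[4-(benzyloxy)-3-methoxyphenyl]-2-(4-bromo-2,6-dimethoxyphenoxy)-3-[(tert-butyldimethylsilyl)oxy]propan-1-ol (erythro) | COc1cc([C@@H](O)[C@H](CO[Si](C)(C)C(C)(C)C)Oc2c(OC)cc(Br)cc2OC)ccc1OCc1ccccc1 | intermediate
23 | aryl bromide A: (1R,2S)-1-[4-(benzyloxy)-3-methoxyphenyl]-2-(4-bromo-2,6-dimethoxyphenoxy)-1,3-bis[(tert-butyldimethylsilyl)oxy]propane | COc1cc([C@@H](O[Si](C)(C)C(C)(C)C)[C@H](CO[Si](C)(C)C(C)(C)C)Oc2c(OC)cc(Br)cc2OC)ccc1OCc1ccccc1 | intermediate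
24 | aryllithium from 23 (Li in place of Br) | COc1cc([C@@H](O[Si](C)(C)C(C)(C)C)[C@H](CO[Si](C)(C)C(C)(C)C)Oc2c(OC)cc([Li])cc2OC)ccc1OCc1ccccc1 | intermediate
25 | arylzinc bromide from 23 (ZnBr in place of Br) | COc1cc([C@@H](O[Si](C)(C)C(C)(C)C)[C@H](CO[Si](C)(C)C(C)(C)C)Oc2c(OC)cc([Zn]Br)cc2OC)ccc1OCc1ccccc1 | intermediate
26 | (1R,5R,6S)-6-(aryl A)-3,7-dioxabicyclo[3.3.0]octan-2-one; aryl A = 3,5-dimethoxyphenyl carrying at O4 the (1R,2S)-1-[4-(benzyloxy)-3-methoxyphenyl]-1,3-bis[(tert-butyldimethylsilyl)oxy]propan-2-yl group; aryl exo | COc1cc([C@@H](O[Si](C)(C)C(C)(C)C)[C@H](CO[Si](C)(C)C(C)(C)C)Oc2c(OC)cc([C@H]3OC[C@H]4[C@@H]3COC4=O)cc2OC)ccc1OCc1ccccc1 | intermediate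
27 | (1R,5R,6S)-6-(aryl A)-3,7-dioxabicyclo[3.3.0]octan-2-ol (both anomers) | COc1cc([C@@H](O[Si](C)(C)C(C)(C)C)[C@H](CO[Si](C)(C)C(C)(C)C)Oc2c(OC)cc([C@H]3OC[C@H]4[C@@H]3COC4O)cc2OC)ccc1OCc1ccccc1 | intermediate
28 | (1R,5R,6S)-6-(aryl A)-2-(phenylsulfonyl)-3,7-dioxabicyclo[3.3.0]octane (both anomers) | COc1cc([C@@H](O[Si](C)(C)C(C)(C)C)[C@H](CO[Si](C)(C)C(C)(C)C)Oc2c(OC)cc([C@H]3OC[C@H]4[C@@H]3COC4S(=O)(=O)c5ccccc5)cc2OC)ccc1OCc1ccccc1 | intermediate
29 | (4S)-4-benzyl-3-(chloroacetyl)-1,3-oxazolidin-2-one | O=C(CCl)N1[C@@H](Cc2ccccc2)COC1=O | starting material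
30 | (4S)-4-benzyl-3-({4-[(1S,2S)-2-(4-bromo-2,6-dimethoxyphenoxy)-1,3-dihydroxypropyl]-2-methoxyphenoxy}acetyl)-1,3-oxazolidin-2-one | COc1cc(Br)cc(OC)c1O[C@@H](CO)[C@@H](O)c1ccc(OCC(=O)N2[C@@H](Cc3ccccc3)COC2=O)c(OC)c1 | intermediate
31 | bis(tert-butyldimethylsilyl) ether of 30 (Cα and Cγ of unit 2) | COc1cc(Br)cc(OC)c1O[C@@H](CO[Si](C)(C)C(C)(C)C)[C@@H](O[Si](C)(C)C(C)(C)C)c1ccc(OCC(=O)N2[C@@H](Cc3ccccc3)COC2=O)c(OC)c1 | intermediate
32 | 4-(benzyloxy)-3-methoxybenzaldehyde | COc1cc(C=O)ccc1OCc1ccccc1 | starting material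
33 | (Z)-dibutylboron enolate of 31 | COc1cc(Br)cc(OC)c1O[C@@H](CO[Si](C)(C)C(C)(C)C)[C@@H](O[Si](C)(C)C(C)(C)C)c1ccc(O/C=C(\OB(CCCC)CCCC)N2[C@@H](Cc3ccccc3)COC2=O)c(OC)c1 | intermediate
34 | syn-aldol adduct: 31 carrying on the imide α-carbon (2S) the (3R)-[4-(benzyloxy)-3-methoxyphenyl]hydroxymethyl group | COc1cc(Br)cc(OC)c1O[C@@H](CO[Si](C)(C)C(C)(C)C)[C@@H](O[Si](C)(C)C(C)(C)C)c1ccc(O[C@H](C(=O)N2[C@@H](Cc3ccccc3)COC2=O)[C@H](O)c2ccc(OCc3ccccc3)c(OC)c2)c(OC)c1 | intermediate
35 | diol: unit 2 (αS,βS) bis-silyl ether; unit 3 (αR,βR, threo) with free Cα and Cγ hydroxyls and 4-O-benzyl | COc1cc(Br)cc(OC)c1O[C@@H](CO[Si](C)(C)C(C)(C)C)[C@@H](O[Si](C)(C)C(C)(C)C)c1ccc(O[C@H](CO)[C@H](O)c2ccc(OCc3ccccc3)c(OC)c2)c(OC)c1 | intermediate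
36 | Cγ-(tert-butyldimethylsilyl) ether of 35 | COc1cc(Br)cc(OC)c1O[C@@H](CO[Si](C)(C)C(C)(C)C)[C@@H](O[Si](C)(C)C(C)(C)C)c1ccc(O[C@H](CO[Si](C)(C)C(C)(C)C)[C@H](O)c2ccc(OCc3ccccc3)c(OC)c2)c(OC)c1 | intermediate
37 | Cα 4-nitrobenzoate of unit 3, inverted (αS,βR) | COc1cc(Br)cc(OC)c1O[C@@H](CO[Si](C)(C)C(C)(C)C)[C@@H](O[Si](C)(C)C(C)(C)C)c1ccc(O[C@H](CO[Si](C)(C)C(C)(C)C)[C@@H](OC(=O)c2ccc(cc2)[N+](=O)[O-])c2ccc(OCc3ccccc3)c(OC)c2)c(OC)c1 | intermediate
38 | erythro alcohol: unit 3 (αS,βR) with free Cα hydroxyl | COc1cc(Br)cc(OC)c1O[C@@H](CO[Si](C)(C)C(C)(C)C)[C@@H](O[Si](C)(C)C(C)(C)C)c1ccc(O[C@H](CO[Si](C)(C)C(C)(C)C)[C@@H](O)c2ccc(OCc3ccccc3)c(OC)c2)c(OC)c1 | intermediate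
39 | aryl bromide B: 5-bromo-1,3-dimethoxybenzene carrying at O2 unit 2 (αS,βS, Cα and Cγ silyl ethers), whose 3-methoxyphenyl ring carries at O4 unit 3 (αS,βR, Cα and Cγ silyl ethers, 4-O-benzyl) | COc1cc(Br)cc(OC)c1O[C@@H](CO[Si](C)(C)C(C)(C)C)[C@@H](O[Si](C)(C)C(C)(C)C)c1ccc(O[C@H](CO[Si](C)(C)C(C)(C)C)[C@@H](O[Si](C)(C)C(C)(C)C)c2ccc(OCc3ccccc3)c(OC)c2)c(OC)c1 | intermediate
40 | aryllithium from 39 (Li in place of Br) | COc1cc([Li])cc(OC)c1O[C@@H](CO[Si](C)(C)C(C)(C)C)[C@@H](O[Si](C)(C)C(C)(C)C)c1ccc(O[C@H](CO[Si](C)(C)C(C)(C)C)[C@@H](O[Si](C)(C)C(C)(C)C)c2ccc(OCc3ccccc3)c(OC)c2)c(OC)c1 | intermediate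
41 | arylzinc bromide from 39 (ZnBr in place of Br) | COc1cc([Zn]Br)cc(OC)c1O[C@@H](CO[Si](C)(C)C(C)(C)C)[C@@H](O[Si](C)(C)C(C)(C)C)c1ccc(O[C@H](CO[Si](C)(C)C(C)(C)C)[C@@H](O[Si](C)(C)C(C)(C)C)c2ccc(OCc3ccccc3)c(OC)c2)c(OC)c1 | intermediate
42 | (1R,2S,5R,6S)-2-(aryl B)-6-(aryl A)-3,7-dioxabicyclo[3.3.0]octane: the target with six tert-butyldimethylsilyl ethers (Cα and Cγ of units 1, 2, 3) and two benzyl ethers (terminal phenols) | COc1cc([C@@H](O[Si](C)(C)C(C)(C)C)[C@H](CO[Si](C)(C)C(C)(C)C)Oc2c(OC)cc([C@H]3OC[C@H]4[C@@H]3CO[C@@H]4c3cc(OC)c(O[C@@H](CO[Si](C)(C)C(C)(C)C)[C@@H](O[Si](C)(C)C(C)(C)C)c4ccc(O[C@H](CO[Si](C)(C)C(C)(C)C)[C@@H](O[Si](C)(C)C(C)(C)C)c5ccc(OCc6ccccc6)c(OC)c5)c(OC)c4)c(OC)c3)cc2OC)ccc1OCc1ccccc1 | intermediate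
43 | target with both terminal phenols as benzyl ethers | COc1cc([C@@H](O)[C@H](CO)Oc2c(OC)cc([C@H]3OC[C@H]4[C@@H]3CO[C@@H]4c3cc(OC)c(O[C@@H](CO)[C@@H](O)c4ccc(O[C@H](CO)[C@@H](O)c5ccc(OCc6ccccc6)c(OC)c5)c(OC)c4)c(OC)c3)cc2OC)ccc1OCc1ccccc1 | intermediate
44 | CNP0316493.3: furofuran (7S,8R,7'S,8'R); unit 1 αR,βS; unit 2 αS,βS; unit 3 αS,βR | COc1cc([C@@H](O)[C@H](CO)Oc2c(OC)cc([C@H]3OC[C@H]4[C@@H]3CO[C@@H]4c3cc(OC)c(O[C@@H](CO)[C@@H](O)c4ccc(O[C@H](CO)[C@@H](O)c5ccc(O)c(OC)c5)c(OC)c4)c(OC)c3)cc2OC)ccc1O | target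

**Step count**
Total steps: 27. Longest linear sequence: 14 steps (6, 7, 8, 17–24, 25, 26, 27).

**Steps most likely to fail**

Step 25 (key step). What may go wrong is incomplete ionization of the anomeric sulfone, loss of a proton from the oxocarbenium ion to give the enol ether, attack on the concave face, or ZnBr2-promoted epimerization at the benzylic C7. The fallback sets out from lactol 27 and aryl bromide 39 and avoids the oxocarbenium ion. Lactol 27 is deprotonated with i-PrMgCl in THF at −20 °C so that it reacts as its hydroxy aldehyde, and aryllithium 40 (from 39 and n-BuLi at −78 °C) is added to give the ring-opened diol F1 as a mixture of C7' carbinol epimers. Treatment with MsCl and Et3N in CH2Cl2 at 0 °C then closes ring B through the para-alkoxybenzylic mesylate and its cation, the C9 oxygen attacking from the less hindered side. This is the classical furofuran closure; it gives the exo-aryl product and comes back to the route at compound 42.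

Step 22 (and likewise step 11). The Mitsunobu inversion may fail through ionization of the activated electron-rich benzylic alcohol (loss of stereospecificity), elimination, or lack of reaction at the hindered carbinol. The fallback sets out from alcohol 36. Oxidation with Dess–Martin periodinane (NaHCO3, CH2Cl2) gives the aryl ketone F2. Reduction with Zn(BH4)2 in Et2O at −40 °C, with the carbonyl and the β-aryloxy oxygen chelated to zinc and hydride delivered anti to the CH2OSi group, should give the erythro alcohol. The route is rejoined at compound 38.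

Step 2. The enamine of the β-silyloxy aldehyde may lose silanolate, and the syn/anti ratio may erode by epimerization α to the aldehyde. The fallback sets out from nitromethane 2 and builds the two centers one after the other. Iminium-catalysed conjugate addition of 2 to (2E)-4-[(tert-butyldimethylsilyl)oxy]but-2-enal (O=C/C=C/CO[Si](C)(C)C(C)(C)C), with the enantiomer of the diphenylprolinol silyl ether that delivers the 3S center, gives nitro aldehyde F3. Enamine-catalysed α-hydroxymethylation with aqueous formaldehyde under catalyst control then gives hydroxymethyl aldehyde F4. This is taken at once into camphorsulfonic acid in MeOH, where desilylation and acetalization rejoin the route at compound 8.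

**Further compounds**
F1 | step 25 | ring-opened diol: (2S,3R,4R)-2-(aryl A)-3-(hydroxymethyl)-4-[(aryl B)(hydroxy)methyl]oxolane, C7' epimers, all silyl and benzyl ethers as in 42 | COc1cc([C@@H](O[Si](C)(C)C(C)(C)C)[C@H](CO[Si](C)(C)C(C)(C)C)Oc2c(OC)cc([C@H]3OC[C@H](C(O)c4cc(OC)c(O[C@@H](CO[Si](C)(C)C(C)(C)C)[C@@H](O[Si](C)(C)C(C)(C)C)c5ccc(O[C@H](CO[Si](C)(C)C(C)(C)C)[C@@H](O[Si](C)(C)C(C)(C)C)c6ccc(OCc7ccccc7)c(OC)c6)c(OC)c5)c(OC)c4)[C@@H]3CO)cc2OC)ccc1OCc1ccccc1
F2 | step 22 | aryl ketone: 36 with the Cα hydroxyl of unit 3 oxidized to C=O | COc1cc(Br)cc(OC)c1O[C@@H](CO[Si](C)(C)C(C)(C)C)[C@@H](O[Si](C)(C)C(C)(C)C)c1ccc(O[C@H](CO[Si](C)(C)C(C)(C)C)C(=O)c2ccc(OCc3ccccc3)c(OC)c2)c(OC)c1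
F3 | step 2 | (3S)-3-{[(tert-butyldimethylsilyl)oxy]methyl}-4-nitrobutanal | O=CC[C@H](CO[Si](C)(C)C(C)(C)C)C[N+](=O)[O-]
F4 | step 2 | (2R,3S)-3-{[(tert-butyldimethylsilyl)oxy]methyl}-2-(hydroxymethyl)-4-nitrobutanal | O=C[C@@H](CO)[C@H](CO[Si](C)(C)C(C)(C)C)C[N+](=O)[O-]
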